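**Retrosynthetic overview**
- The tridepside is cut at its two aryl ester bonds. The ring B to ring C ester (at O4 of ring C) is the last skeletal bond made. Rings A and B come from bought arenes: methyl orsellinate for ring A, and 2,4-dihydroxy-6-methylbenzaldehyde for ring B, with the formyl group serving as the masked ring B acid.
- Only ring C is built from acyclic material. Its C2 methoxy and C4 acyloxy oxygens would be two similar phenols in an orsellinate, but in methyl 6-methyl-2,4-dioxocyclohexane-1-carboxylate they differ: the C4 oxygen belongs to a vinylogous acid flanked by CH and CH2, whereas the C2 oxygen belongs to a beta-keto ester next to C1.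
- The dione is disconnected at C1-C6 (Michael addition) and C3-C4 (Dieckmann closure) to methyl acetoacetate and methyl (E)-crotonate.
- Order: the ring C carbocycle is closed first, in its saturated form (step 1, the only ring-forming step). The A-B acid is then assembled (steps 2-7). Finally O4 is acylated, O2 is methylated, ring C is dehydrogenated and the benzyl group is removed (steps 8-11).

Key step: step 1

Remark: compounds 3, 4, 15 and 16 carry sp3 centres at C1 and/or C6 of ring C. They are racemic (3, 4 and 15 are also diastereomer and tautomer mixtures) and are drawn without stereodescriptors, because both centres are erased in step 10 and the target is achiral.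

**Step 1**
Reactants: 1 methyl acetoacetate; 2 methyl (E)-crotonate
Product: 4 methyl 6-methyl-2,4-dioxocyclohexane-1-carboxylate (racemic; enolised), via Michael adduct 3 (not isolated)
Conditions: NaOMe (1.05 equiv), MeOH, reflux; then cold aq. HCl
Reagents that add atoms: none
Why: Methoxide converts 1 into its doubly stabilised enolate, whose central carbon adds 1,4 to crotonate 2 (Michael addition, C1-C6 bond) to give 3; proton transfer then places the charge on the acetyl methyl, which attacks the distal ester in a Dieckmann (intramolecular Claisen) condensation that forms the C3-C4 bond and expels methoxide. The closest known reaction type is the alkoxide-mediated annulation of acetoacetates with crotonates to dihydroresorcylates. Ring C closes in the 6-exo-trig mode, the only strain-free closure open to 3, since every other enolate-carbonyl pairing would give a four-membered ring. The two sp3 centres (C1, C6) form without control as an epimerisable, largely enolised racemate, which is immaterial because both are erased on aromatisation. The step needs the central carbon to do the Michael addition and the terminal carbon to do the acylation, which follows from the order of enolate stabilities, and it is driven forward by irreversible deprotonation of the acidic dione, whose sodium salt should separate from methanol.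

**Step 2**
Reactants: 5 methyl orsellinate (methyl 2,4-dihydroxy-6-methylbenzoate)
Product: 6 methyl 2-hydroxy-4-methoxy-6-methylbenzoate
Conditions: MeI (1.05 equiv), K2CO3, acetone, reflux
Reagents that add atoms: iodomethane, CI
Why: Williamson ether synthesis in which the C4 hydroxyl, more acidic and not hydrogen-bonded to the ester, should be alkylated in preference to the chelated C2 hydroxyl when the methylating agent is limited to about one equivalent.

**Step 3**
Reactants: 6 methyl 2-hydroxy-4-methoxy-6-methylbenzoate
Product: 7 methyl 2-(benzyloxy)-4-methoxy-6-methylbenzoate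
Conditions: BnBr, K2CO3, DMF, 60 °C
Reagents that add atoms: benzyl bromide, BrCc1ccccc1
Why: Williamson benzylation of the remaining chelated phenol, which needs only the more forcing DMF/heat conditions and has no competing nucleophilic site.

**Step 4**
Reactants: 7 methyl 2-(benzyloxy)-4-methoxy-6-methylbenzoate
Product: 8 2-(benzyloxy)-4-methoxy-6-methylbenzoic acid
Conditions: KOH, DMSO/H2O, 90 °C; then cold dilute HCl
Reagents that add atoms: potassium hydroxide, [K+].[OH-]
Why: Saponification of a di-ortho-substituted benzoate, which requires poorly solvated hydroxide in hot aqueous DMSO but leaves the benzyl and methyl ethers untouched; cold acidification avoids decarboxylation of the electron-rich acid.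

**Step 5**
Reactants: 8 2-(benzyloxy)-4-methoxy-6-methylbenzoic acid; 9 2,4-dihydroxy-6-methylbenzaldehyde
Product: 11 4-formyl-3-hydroxy-5-methylphenyl 2-(benzyloxy)-4-methoxy-6-methylbenzoate, via acid chloride 10 (not isolated)
Conditions: (COCl)2, cat. DMF, CH2Cl2, 0 °C to rt, evaporate; then 9 (1.1 equiv), Et3N, cat. DMAP, CH2Cl2, 0 °C to rt
Reagents that add atoms: none
Why: Acid chloride formation followed by base-mediated phenol acylation, in which the C4 hydroxyl of 9 (para to the formyl group, the more acidic one) should react selectively because the C2 hydroxyl is deactivated by its hydrogen bond to the aldehyde.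

**Step 6**
Reactants: 11 4-formyl-3-hydroxy-5-methylphenyl 2-(benzyloxy)-4-methoxy-6-methylbenzoate
Product: 12 4-formyl-3-methoxy-5-methylphenyl 2-(benzyloxy)-4-methoxy-6-methylbenzoate
Conditions: MeI, K2CO3, DMF, rt
Reagents that add atoms: iodomethane, CI
Why: Williamson methylation of the only free phenol; the aryl ester should survive anhydrous carbonate because its carbonyl is shielded by the ortho benzyloxy and methyl groups.

**Step 7**
Reactants: 12 4-formyl-3-methoxy-5-methylphenyl 2-(benzyloxy)-4-methoxy-6-methylbenzoate
Product: 13 4-{[2-(benzyloxy)-4-methoxy-6-methylbenzoyl]oxy}-2-methoxy-6-methylbenzoic acid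
Conditions: NaClO2, NaH2PO4, 2-methyl-2-butene, t-BuOH/THF/H2O, rt
Reagents that add atoms: sodium chlorite, [Na+].[O-]Cl=O
Why: Pinnick oxidation, a mildly acidic aldehyde-to-acid oxidation that tolerates the aryl ester and the benzyl ether, with the alkene scavenger removing hypochlorite before it can chlorinate the electron-rich rings.

**Step 8**
Reactants: 13 4-{[2-(benzyloxy)-4-methoxy-6-methylbenzoyl]oxy}-2-methoxy-6-methylbenzoic acid; 4 methyl 6-methyl-2,4-dioxocyclohexane-1-carboxylate
Product: 15 methyl 4-[(4-{[2-(benzyloxy)-4-methoxy-6-methylbenzoyl]oxy}-2-methoxy-6-methylbenzoyl)oxy]-6-methyl-2-oxocyclohex-3-ene-1-carboxylate (racemic), via acid chloride 14 (not isolated)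
Conditions: (COCl)2, cat. DMF, CH2Cl2, 0 °C to rt, evaporate; then 4, Et3N, CH2Cl2, 0 °C to rt (no DMAP)
Reagents that add atoms: none
Why: O-acylation of the triethylammonium enolate of a cyclic 1,3-dione to an enol ester, where the di-ortho-substituted acid chloride should take the unhindered vinylogous-acid oxygen at C4 (flanked by CH and CH2) and not the C2 oxygen beside the C1 ester; omitting acyl-transfer catalysts disfavours O-to-C migration to C3.

**Step 9**
Reactants: 15 enol ester (methyl 4-aroyloxy-6-methyl-2-oxocyclohex-3-ene-1-carboxylate as named in step 8)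
Product: 16 methyl 4-[(4-{[2-(benzyloxy)-4-methoxy-6-methylbenzoyl]oxy}-2-methoxy-6-methylbenzoyl)oxy]-2-methoxy-6-methylcyclohexa-1,3-diene-1-carboxylate (racemic)
Conditions: Me2SO4, Cs2CO3, anhydrous MeCN, 0 °C to rt
Reagents that add atoms: dimethyl sulfate, COS(=O)(=O)OC
Why: O-alkylation of a beta-keto ester enolate, favoured by the hard sulfate electrophile, the loosely paired caesium enolate in a dipolar aprotic solvent and the crowding at tertiary C1 next to the C6 methyl, with a non-nucleophilic base so that the enol ester at C4 is not cleaved.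

**Step 10**
Reactants: 16 dienol ether (methyl 4-aroyloxy-2-methoxy-6-methylcyclohexa-1,3-diene-1-carboxylate as named in step 9)
Product: 17 methyl 4-[(4-{[2-(benzyloxy)-4-methoxy-6-methylbenzoyl]oxy}-2-methoxy-6-methylbenzoyl)oxy]-2-methoxy-6-methylbenzoate
Conditions: DDQ (1.1 equiv), anhydrous CH2Cl2, rt
Reagents that add atoms: none
Why: Quinone dehydrogenation of a cyclohexa-1,3-diene, in which hydride loss from tertiary C6 gives a pentadienyl cation stabilised by the C2 methoxy and C4 acyloxy oxygens and proton loss from C5 then gives the arene, while the benzyl aryl ether ortho to a carbonyl is a poor hydride donor at room temperature.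

**Step 11**
Reactants: 17 benzyl-protected tridepside
Product: 18 methyl 4-({4-[(2-hydroxy-4-methoxy-6-methylbenzoyl)oxy]-2-methoxy-6-methylbenzoyl}oxy)-2-methoxy-6-methylbenzoate (CNP0362907.0)
Conditions: H2 (1 atm), 10% Pd/C, EtOAc, rt
Reagents that add atoms: none
Why: Hydrogenolysis of the benzyl aryl ether under neutral conditions, which leaves the two depside esters and the methyl ester intact and releases the ring A phenol.

**Compound list**
1 | methyl acetoacetate | COC(=O)CC(C)=O | starting material
2 | methyl (E)-crotonate | COC(=O)/C=C/C | starting material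
3 | dimethyl 2-acetyl-3-methylpentanedioate (Michael adduct, diastereomer mixture, not isolated) | COC(=O)CC(C)C(C(C)=O)C(=O)OC | intermediate
4 | methyl 6-methyl-2,4-dioxocyclohexane-1-carboxylate (racemic, enolised) | COC(=O)C1C(C)CC(=O)CC1=O | intermediate
5 | methyl orsellinate (methyl 2,4-dihydroxy-6-methylbenzoate) | COC(=O)c1c(C)cc(O)cc1O | starting material
6 | methyl 2-hydroxy-4-methoxy-6-methylbenzoate | COC(=O)c1c(C)cc(OC)cc1O | intermediate
7 | methyl 2-(benzyloxy)-4-methoxy-6-methylbenzoate | COC(=O)c1c(C)cc(OC)cc1OCc1ccccc1 | intermediate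
8 | 2-(benzyloxy)-4-methoxy-6-methylbenzoic acid | OC(=O)c1c(C)cc(OC)cc1OCc1ccccc1 | intermediate
9 | 2,4-dihydroxy-6-methylbenzaldehyde | O=Cc1c(C)cc(O)cc1O | starting material
10 | 2-(benzyloxy)-4-methoxy-6-methylbenzoyl chloride (not isolated) | ClC(=O)c1c(C)cc(OC)cc1OCc1ccccc1 | intermediate
11 | 4-formyl-3-hydroxy-5-methylphenyl 2-(benzyloxy)-4-methoxy-6-methylbenzoate | O=Cc1c(C)cc(OC(=O)c2c(C)cc(OC)cc2OCc2ccccc2)cc1O | intermediate
12 | 4-formyl-3-methoxy-5-methylphenyl 2-(benzyloxy)-4-methoxy-6-methylbenzoate | O=Cc1c(C)cc(OC(=O)c2c(C)cc(OC)cc2OCc2ccccc2)cc1OC | intermediate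
13 | 4-{[2-(benzyloxy)-4-methoxy-6-methylbenzoyl]oxy}-2-methoxy-6-methylbenzoic acid | OC(=O)c1c(C)cc(OC(=O)c2c(C)cc(OC)cc2OCc2ccccc2)cc1OC | intermediate
14 | 4-{[2-(benzyloxy)-4-methoxy-6-methylbenzoyl]oxy}-2-methoxy-6-methylbenzoyl chloride (not isolated) | ClC(=O)c1c(C)cc(OC(=O)c2c(C)cc(OC)cc2OCc2ccccc2)cc1OC | intermediate
15 | methyl 4-[(4-{[2-(benzyloxy)-4-methoxy-6-methylbenzoyl]oxy}-2-methoxy-6-methylbenzoyl)oxy]-6-methyl-2-oxocyclohex-3-ene-1-carboxylate (racemic) | COC(=O)C1C(C)CC(OC(=O)c2c(C)cc(OC(=O)c3c(C)cc(OC)cc3OCc3ccccc3)cc2OC)=CC1=O | intermediate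
16 | methyl 4-[(4-{[2-(benzyloxy)-4-methoxy-6-methylbenzoyl]oxy}-2-methoxy-6-methylbenzoyl)oxy]-2-methoxy-6-methylcyclohexa-1,3-diene-1-carboxylate (racemic) | COC(=O)C1=C(OC)C=C(OC(=O)c2c(C)cc(OC(=O)c3c(C)cc(OC)cc3OCc3ccccc3)cc2OC)CC1C | intermediate
17 | methyl 4-[(4-{[2-(benzyloxy)-4-methoxy-6-methylbenzoyl]oxy}-2-methoxy-6-methylbenzoyl)oxy]-2-methoxy-6-methylbenzoate | COC(=O)c1c(C)cc(OC(=O)c2c(C)cc(OC(=O)c3c(C)cc(OC)cc3OCc3ccccc3)cc2OC)cc1OC | intermediate
18 | methyl 4-({4-[(2-hydroxy-4-methoxy-6-methylbenzoyl)oxy]-2-methoxy-6-methylbenzoyl}oxy)-2-methoxy-6-methylbenzoate (CNP0362907.0) | COC(=O)c1c(C)cc(OC(=O)c2c(C)cc(OC(=O)c3c(C)cc(OC)cc3O)cc2OC)cc1OC | target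

**Step count**
Total: 11 steps. Longest linear sequence: 10 steps (5 to 18 through steps 2-7 and 8-11); the ring C branch is 5 steps (step 1, then 8-11).

**Steps most likely to fail**

Step 9. What may go wrong is C-methylation at C1 in place of O-methylation, or base-induced acyl transfer from the enol ester before the enolate is trapped. The fallback sets out from 15 and comes back at 17, and it moves the methylation to a phenol. 15 is dehydrogenated first with DDQ in 1,4-dioxane at reflux, acting through the beta-keto ester enol, which should give methyl 4-[(4-{[2-(benzyloxy)-4-methoxy-6-methylbenzoyl]oxy}-2-methoxy-6-methylbenzoyl)oxy]-2-hydroxy-6-methylbenzoate F1. Its only free hydroxyl is the chelated C2 phenol, so MeI, K2CO3 in acetone at reflux should then give 17 without any O-versus-C question.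

Step 8. What may go wrong is acylation at the C2 enol oxygen, O-to-C acyl migration to C3, or sluggish acyl transfer from the di-ortho-substituted acid chloride to the weakly nucleophilic dione enolate. The fallback sets out from methyl orsellinate 5 (with acid chloride 14 made as in step 8) and comes back at 17. Ring C is taken as an arene and its oxygens are told apart by a protecting group. BnBr, K2CO3 in acetone should give methyl 4-(benzyloxy)-2-hydroxy-6-methylbenzoate F2. MeI, K2CO3 in DMF should give methyl 4-(benzyloxy)-2-methoxy-6-methylbenzoate F3. H2, Pd/C in EtOAc should give methyl 4-hydroxy-2-methoxy-6-methylbenzoate F4. Acylation of F4 with 14 (Et3N, DMAP, CH2Cl2) should give 17.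

Step 10. What may go wrong is hydride abstraction at the benzylic CH2 of the ring A benzyl ether, cycloaddition of the quinone to the electron-rich diene, or hydrolysis of the enol ether by the acidic hydroquinone and adventitious water. The fallback sets out from 16 and comes back at 17, and it replaces direct dehydrogenation by bromination and dehydrobromination. NBS with catalytic AIBN in PhCF3 at 70 °C should abstract the weak tertiary C6-H and give the allylic bromide methyl 4-[(4-{[2-(benzyloxy)-4-methoxy-6-methylbenzoyl]oxy}-2-methoxy-6-methylbenzoyl)oxy]-6-bromo-2-methoxy-6-methylcyclohexa-1,3-diene-1-carboxylate F5. Without isolation, DBU at rt should remove HBr across C5-C6 to give 17.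

**Further compounds**
F1 | step 9 | methyl 4-[(4-{[2-(benzyloxy)-4-methoxy-6-methylbenzoyl]oxy}-2-methoxy-6-methylbenzoyl)oxy]-2-hydroxy-6-methylbenzoate | COC(=O)c1c(C)cc(OC(=O)c2c(C)cc(OC(=O)c3c(C)cc(OC)cc3OCc3ccccc3)cc2OC)cc1O
F2 | step 8 | methyl 4-(benzyloxy)-2-hydroxy-6-methylbenzoate | COC(=O)c1c(C)cc(OCc2ccccc2)cc1O
F3 | step 8 | methyl 4-(benzyloxy)-2-methoxy-6-methylbenzoate | COC(=O)c1c(C)cc(OCc2ccccc2)cc1OC
F4 | step 8 | methyl 4-hydroxy-2-methoxy-6-methylbenzoate | COC(=O)c1c(C)cc(O)cc1OC
F5 | step 10 | methyl 4-[(4-{[2-(benzyloxy)-4-methoxy-6-methylbenzoyl]oxy}-2-methoxy-6-methylbenzoyl)oxy]-6-bromo-2-methoxy-6-methylcyclohexa-1,3-diene-1-carboxylate (racemic) | COC(=O)C1=C(OC)C=C(OC(=O)c2c(C)cc(OC(=O)c3c(C)cc(OC)cc3OCc3ccccc3)cc2OC)CC1(C)Br
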